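**Plan**

1. Retrosynthetic cuts: both aryl-ether C–O bonds of the spiro unit are cut, O-7 (flavan ring A)–C-2' first and O (ring D)–C(spiro) second, which opens both five-membered rings to an acyclic α-aryl chalcone. Then Cα=Cβ (Knoevenagel) and C-8 (ring A)–Cα (Pd enolate arylation) are cut, leaving a flavan bromide, a phloroacetophenone and 4-hydroxybenzaldehyde, all protected.
2. Enabling feature: the spiro carbon (Cα) is α to the ring D ketone, benzylic on C-8 of ring A (ortho to O-7), and bonded to C-2' (Cβ), the benzylic carbon of the 4-hydroxyphenyl ring E. Two-electron oxidation of the chalcone therefore gives an ortho/para bis-quinone methide whose two termini, Cα and Cβ, are the two carbons that need an aryl-ether oxygen, each within 5-exo reach of its phenol.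
3. Forward order: (2S)-naringenin → protected (S)-flavan → 8-bromide; arylation of the ring D methyl ketone; condensation with the ring E aldehyde; MOM removal; oxidative double cyclisation (benzofuranone ring first, dihydrofuran ring second); hydrogenolysis.
4. Stereochemistry: flavan C-2 comes from (2S)-naringenin; the spiro centre from a chiral phosphoric acid in the first oxa-conjugate addition; C-2' from the spiro centre in the second, reversible addition.
5. Labels: rings A/B/C are the flavan benzo, 2-aryl and pyran rings; ring D is the phloroglucinol ring; ring E is the second 4-hydroxyphenyl ring.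

Key step: step 9

Assumption: (2S)-naringenin is taken as available in high enantiomeric purity, and the cis relation of the C-2' aryl group to the benzofuranone ring oxygen found in the target is taken to be the more stable arrangement at this epimerisable centre.

**Route**

Step 1
Reactants: 1 (2S)-naringenin
Product: 2 (S)-5-hydroxy-7-(methoxymethoxy)-2-[4-(methoxymethoxy)phenyl]chroman-4-one
Conditions: MOMCl (2.4 equiv), i-Pr2NEt (3 equiv), CH2Cl2/DMF, 0 °C → rt
Reagents that add atoms: chloromethyl methyl ether (MOMCl), COCCl
Why: Williamson-type MOM ether formation at the two acidic, unhindered phenols (7-OH, 4'-OH), while the 5-OH is hydrogen-bonded to the C-4 carbonyl and stays free; the weak amine base at or below room temperature should not open the flavanone ring, so C-2 stays (S).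

Step 2
Reactants: 2 (S)-5-hydroxy-7-(methoxymethoxy)-2-[4-(methoxymethoxy)phenyl]chroman-4-one
Product: 4 (S)-7-(methoxymethoxy)-2-[4-(methoxymethoxy)phenyl]chroman-5-ol, via O-5 ethyl carbonate 3 (not isolated)
Conditions: ClCO2Et (1.2 equiv), Et3N (1.3 equiv), THF, 0 °C; then NaBH4 (4 equiv), THF/H2O, 0 °C → rt
Reagents that add atoms: none
Why: Reductive deoxygenation of an ortho-hydroxyaryl ketone through its aryl ethyl carbonate: hydride reduction of C-4, carbonate transfer and loss of ethyl carbonate give an ortho-quinone methide that NaBH4 reduces to CH2, freeing the 5-OH again and leaving the remote C-2 centre untouched.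

Step 3
Reactants: 4 (S)-7-(methoxymethoxy)-2-[4-(methoxymethoxy)phenyl]chroman-5-ol
Product: 5 (S)-5-(benzyloxy)-7-(methoxymethoxy)-2-[4-(methoxymethoxy)phenyl]chromane
Conditions: BnBr (1.2 equiv), K2CO3 (2 equiv), DMF, rt
Reagents that add atoms: benzyl bromide, BrCc1ccccc1
Why: Williamson ether synthesis on the now unchelated 5-OH; the benzyl group is kept to the end so that ring A can later form a quinone methide only through O-7.

Step 4
Reactants: 5 (S)-5-(benzyloxy)-7-(methoxymethoxy)-2-[4-(methoxymethoxy)phenyl]chromane
Product: 6 (S)-5-(benzyloxy)-8-bromo-7-(methoxymethoxy)-2-[4-(methoxymethoxy)phenyl]chromane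
Conditions: NBS (1.0 equiv), CH2Cl2, −40 → 0 °C, dark
Reagents that add atoms: N-bromosuccinimide, O=C1CCC(=O)N1Br
Why: Electrophilic aromatic bromination of the doubly activated ring A, expected at C-8 as is usual for 5,7-di-O-alkylflavans, C-6 being flanked by two bulky ether groups.

Step 5
Reactants: 7 1-[2,4-bis(benzyloxy)-6-hydroxyphenyl]ethan-1-one
Product: 8 1-[2,4-bis(benzyloxy)-6-(methoxymethoxy)phenyl]ethan-1-one
Conditions: NaH (1.2 equiv), MOMCl (1.3 equiv), DMF, 0 °C → rt
Reagents that add atoms: chloromethyl methyl ether (MOMCl), COCCl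
Why: Williamson-type MOM ether formation; the chelated ortho-hydroxyl needs full deprotonation to the phenoxide before it is alkylated.

Step 6
Reactants: 6 (S)-5-(benzyloxy)-8-bromo-7-(methoxymethoxy)-2-[4-(methoxymethoxy)phenyl]chromane; 8 1-[2,4-bis(benzyloxy)-6-(methoxymethoxy)phenyl]ethan-1-one (1.2 equiv)
Product: 9 1-[2,4-bis(benzyloxy)-6-(methoxymethoxy)phenyl]-2-{(S)-5-(benzyloxy)-7-(methoxymethoxy)-2-[4-(methoxymethoxy)phenyl]chroman-8-yl}ethan-1-one (deoxybenzoin)
Conditions: Pd(OAc)2 (5 mol %), XPhos (10 mol %), NaOt-Bu (2.2 equiv), toluene, 80 °C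
Reagents that add atoms: none
Why: Palladium-catalysed α-arylation of the methyl ketone enolate; the bulky electron-rich biarylphosphine should allow oxidative addition into the electron-rich, doubly ortho-oxygenated C–Br bond, and the crowded product enolate should resist a second arylation.

Step 7
Reactants: 9 deoxybenzoin; 10 4-(methoxymethoxy)benzaldehyde
Product: 11 (E)-1-[2,4-bis(benzyloxy)-6-(methoxymethoxy)phenyl]-2-{(S)-5-(benzyloxy)-7-(methoxymethoxy)-2-[4-(methoxymethoxy)phenyl]chroman-8-yl}-3-[4-(methoxymethoxy)phenyl]prop-2-en-1-one (α-aryl chalcone)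
Conditions: piperidine (0.5 equiv), AcOH (0.5 equiv), toluene, reflux, Dean–Stark
Reagents that add atoms: none
Why: Knoevenagel-type aldol condensation of the activated methylene of the deoxybenzoin with a non-enolisable aldehyde, driven by azeotropic removal of water; the (E) isomer is expected, but the alkene geometry is irrelevant because it is lost in step 9.

Step 8
Reactants: 11 α-aryl chalcone
Product: 12 (E)-1-[2,4-bis(benzyloxy)-6-hydroxyphenyl]-2-[(S)-5-(benzyloxy)-7-hydroxy-2-(4-hydroxyphenyl)chroman-8-yl]-3-(4-hydroxyphenyl)prop-2-en-1-one (tetraphenol chalcone)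
Conditions: HCl (2 M in MeOH), THF, rt
Reagents that add atoms: none
Why: Acid-catalysed transacetalisation of the four aryl MOM ethers to methanol; benzyl ethers and the flavan ether are inert to dilute acid at room temperature, and the mild conditions are chosen so that the ortho-hydroxychalcone does not cyclise to a flavanone.

Step 9
Reactants: 12 tetraphenol chalcone
Product: 15 tri-O-benzyl daphnodorin C (benzyl on O-4 and O-6 of the benzofuranone and on flavan O-5; spiro centre S; C-2' S; flavan C-2 S), via bis-quinone methide 13 (not isolated), via spiro para-quinone methide 14 (not isolated)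
Conditions: (R)-TRIP [(R)-3,3'-bis(2,4,6-triisopropylphenyl)-1,1'-binaphthyl-2,2'-diyl hydrogen phosphate] (10 mol %), DDQ (1.05 equiv, slow addition), 4 Å MS, CH2Cl2/toluene, −40 → −10 °C
Reagents that add atoms: none
Why: Proposed new method: DDQ removes the hydrogens of the ring E OH and the ring A 7-OH from the cross-conjugated bis-phenol to give the ortho/para bis-quinone methide 13; the ring D ortho-OH then adds to Cα (terminus of the ring A ortho-quinone methide) to form the benzofuranone and rearomatise ring A (14), and the regenerated 7-OH adds to Cβ (terminus of the ring E para-quinone methide) to close the dihydrofuran. The closest known reaction types are chiral-phosphoric-acid-catalysed additions of O–H nucleophiles to ortho-quinone methides formed in situ (including fully substituted ones from tertiary benzylic alcohols), DDQ-driven oxidative couplings under chiral phosphate control, and the oxidative cyclisation of 2'-hydroxychalcones to aurones, which is interrupted here because Cα carries no hydrogen. Both rings close in the 5-exo-trig mode as oxa-conjugate additions, a 1,4-addition to the ortho-quinone methide followed by a 1,6-addition to the para-quinone methide. The spiro centre is set in the first addition by the acid, which is expected to bridge the C-7 carbonyl of the quinone methide and the ring D OH and so deliver oxygen to one face of planar Cα (the flavan centre is too remote to interfere; the antipode of the acid that gives the S centre is fixed in a trial run, R being written here). C-2' is set in the second addition by the spiro centre, the aryl ring taking the side of the ring oxygen away from the carbonyl, and it can equilibrate to this arrangement by reversible ring opening while the ring E OH is free. The step needs oxidation at the hydroxystilbene unit and not at the flavan benzylic positions (it is the most electron-rich conjugated phenol system; one equivalent of DDQ at low temperature), and 5-exo attack at Cα and not 6-endo attack at Cβ, which the twist of the aroyl group between its 6'-benzyloxy group and ring A should secure by holding the chelated OH above Cα; O-5 is benzylated so that ring A can form only the O-7 quinone methide.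

Step 10
Reactants: 15 tri-O-benzyl daphnodorin C
Product: 16 daphnodorin C (spiro centre S; C-2' S; flavan C-2 S)
Conditions: H2 (1 atm), Pd/C (10 wt %), EtOAc/MeOH, rt
Reagents that add atoms: none
Why: Hydrogenolysis of the three aryl benzyl ethers under neutral conditions, the standard final deprotection in flavan chemistry, which should leave the cyclic benzylic ethers at flavan C-2 and C-2' and the vinylogous-ester ketone untouched.

**Compound list**

1 | (2S)-naringenin, (S)-5,7-dihydroxy-2-(4-hydroxyphenyl)chroman-4-one | Oc1cc(O)c2c(c1)O[C@H](c1ccc(O)cc1)CC2=O | starting material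
2 | (S)-5-hydroxy-7-(methoxymethoxy)-2-[4-(methoxymethoxy)phenyl]chroman-4-one | COCOc1cc(O)c2c(c1)O[C@H](c1ccc(OCOC)cc1)CC2=O | intermediate
3 | (S)-ethyl 7-(methoxymethoxy)-2-[4-(methoxymethoxy)phenyl]-4-oxochroman-5-yl carbonate (not isolated) | COCOc1cc(OC(=O)OCC)c2c(c1)O[C@H](c1ccc(OCOC)cc1)CC2=O | intermediate
4 | (S)-7-(methoxymethoxy)-2-[4-(methoxymethoxy)phenyl]chroman-5-ol | COCOc1cc(O)c2c(c1)O[C@H](c1ccc(OCOC)cc1)CC2 | intermediate
5 | (S)-5-(benzyloxy)-7-(methoxymethoxy)-2-[4-(methoxymethoxy)phenyl]chromane | COCOc1cc(OCc3ccccc3)c2c(c1)O[C@H](c1ccc(OCOC)cc1)CC2 | intermediate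
6 | (S)-5-(benzyloxy)-8-bromo-7-(methoxymethoxy)-2-[4-(methoxymethoxy)phenyl]chromane | COCOc1cc(OCc3ccccc3)c2c(c1Br)O[C@H](c1ccc(OCOC)cc1)CC2 | intermediate
7 | 1-[2,4-bis(benzyloxy)-6-hydroxyphenyl]ethan-1-one | CC(=O)c1c(O)cc(OCc2ccccc2)cc1OCc1ccccc1 | starting material
8 | 1-[2,4-bis(benzyloxy)-6-(methoxymethoxy)phenyl]ethan-1-one | CC(=O)c1c(OCOC)cc(OCc2ccccc2)cc1OCc1ccccc1 | intermediate
9 | deoxybenzoin, 1-[2,4-bis(benzyloxy)-6-(methoxymethoxy)phenyl]-2-{(S)-5-(benzyloxy)-7-(methoxymethoxy)-2-[4-(methoxymethoxy)phenyl]chroman-8-yl}ethan-1-one | O=C(Cc1c(OCOC)cc(OCc3ccccc3)c2c1O[C@H](c1ccc(OCOC)cc1)CC2)c1c(OCOC)cc(OCc2ccccc2)cc1OCc1ccccc1 | intermediate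
10 | 4-(methoxymethoxy)benzaldehyde | O=Cc1ccc(OCOC)cc1 | starting material
11 | (E)-α-aryl chalcone, fully protected (four MOM, three benzyl) | O=C(c1c(OCOC)cc(OCc2ccccc2)cc1OCc1ccccc1)/C(=C/c1ccc(OCOC)cc1)c1c(OCOC)cc(OCc3ccccc3)c2c1O[C@H](c1ccc(OCOC)cc1)CC2 | intermediate
12 | (E)-tetraphenol chalcone (free: ring D ortho-OH, ring A 7-OH, ring B OH, ring E OH) | O=C(c1c(O)cc(OCc2ccccc2)cc1OCc1ccccc1)/C(=C/c1ccc(O)cc1)c1c(O)cc(OCc3ccccc3)c2c1O[C@H](c1ccc(O)cc1)CC2 | intermediate
13 | bis-quinone methide (ring A as 7-oxo ortho-quinone methide at C-8=Cα; ring E as para-quinone methide at Cβ; not isolated) | O=C(c1c(O)cc(OCc2ccccc2)cc1OCc1ccccc1)C(C=C1C=CC(=O)C=C1)=C1C(=O)C=C(OCc3ccccc3)C2=C1O[C@H](c1ccc(O)cc1)CC2 | intermediate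
14 | spiro para-quinone methide: 2-(flavan-8-yl)-2-[(4-oxocyclohexa-2,5-dien-1-ylidene)methyl]-4,6-bis(benzyloxy)benzofuran-3(2H)-one, quaternary centre with the spatial arrangement of the final spiro centre (not isolated) | O=C1c2c(OCc3ccccc3)cc(OCc3ccccc3)cc2O[C@]1(C=C1C=CC(=O)C=C1)c1c(O)cc(OCc3ccccc3)c2c1O[C@H](c1ccc(O)cc1)CC2 | intermediate
15 | tri-O-benzyl daphnodorin C (spiro S; C-2' S; flavan C-2 S) | O=C1c2c(OCc3ccccc3)cc(OCc3ccccc3)cc2O[C@]12c1c(cc(OCc3ccccc3)c3c1O[C@H](c1ccc(O)cc1)CC3)O[C@H]2c1ccc(O)cc1 | intermediate
16 | daphnodorin C (spiro S; C-2' S; flavan C-2 S) | O=C1c2c(O)cc(O)cc2O[C@]12c1c(cc(O)c3c1O[C@H](c1ccc(O)cc1)CC3)O[C@H]2c1ccc(O)cc1 | target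

**Step count and risks**

Total steps: 10. Longest linear sequence: 9 steps (steps 1–4 and 6–10, from naringenin).

Steps most likely to fail:

1. Step 9. The uncatalysed 5-exo ring closure of the tethered phenol onto the very reactive quinone methide may outrun the acid-bound pathway, giving poor facial selectivity at the spiro carbon. Fallback: reagent control is given up and the stereochemical problem becomes a separation. Compound 12 is oxidised with Ag2O (1.2 equiv, acetone/benzene, rt), the classical way of turning 4-hydroxystilbenes and propenylphenols into quinone methides that are trapped by internal oxygen nucleophiles. This should give 15 together with its isomer of opposite configuration at the spiro carbon and at C-2', tri-O-benzyl 2',spiro-bis-epi-daphnodorin C F1. Because the (S)-flavan centre is untouched, 15 and F1 are diastereomers and are separated by chromatography (preparative HPLC if needed). The route is rejoined at 15.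

2. Step 7. The doubly ortho-flanked methylene of 9 may fail to condense, or the aldol stage may revert under the equilibrium conditions. Fallback: the condensation is split into an irreversible directed aldol addition and a separate elimination, starting from 9. The lithium enolate (LiHMDS, THF, −78 °C) is added to aldehyde 10 to give the β-hydroxy ketone F2 (diastereomer mixture, of no consequence). Mesylation (MsCl, Et3N, CH2Cl2, 0 °C) gives the mesylate F3, which is not isolated and is eliminated with DBU (E1cB) to 11.

3. Step 6. Oxidative addition into the electron-rich, doubly ortho-oxygenated C–Br bond may be slow, with hydrodebromination competing. Fallback: the C-8–Cα bond is made by Suzuki–Miyaura coupling instead, starting from 6, 8 and 10.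
   - Bromide 6 undergoes bromine–lithium exchange (n-BuLi, THF, −78 °C); quenching with B(OMe)3 and aqueous NH4Cl work-up gives the boronic acid F4.
   - Separately, 8 and 10 are condensed (KOH, EtOH, Claisen–Schmidt) to the chalcone F5.
   - F5 is brominated (Br2, CH2Cl2, 0 °C) to the dibromide F6 (not isolated) and dehydrobrominated with Et3N to the α-bromochalcone F7.
   - Coupling of F4 with F7 (Pd(OAc)2, SPhos, K3PO4, toluene/H2O, 80 °C) gives 11, so steps 6 and 7 are both bypassed and the route is rejoined at 11.

**Further compounds**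

F1 | step 9 | tri-O-benzyl 2',spiro-bis-epi-daphnodorin C (spiro R; C-2' R; flavan C-2 S) | O=C1c2c(OCc3ccccc3)cc(OCc3ccccc3)cc2O[C@@]12c1c(cc(OCc3ccccc3)c3c1O[C@H](c1ccc(O)cc1)CC3)O[C@@H]2c1ccc(O)cc1
F2 | step 7 | β-hydroxy ketone (aldol adduct of 9 and 10; mixture of diastereomers at the two new centres) | O=C(c1c(OCOC)cc(OCc2ccccc2)cc1OCc1ccccc1)C(C(O)c1ccc(OCOC)cc1)c1c(OCOC)cc(OCc3ccccc3)c2c1O[C@H](c1ccc(OCOC)cc1)CC2
F3 | step 7 | mesylate of F2 (not isolated) | O=C(c1c(OCOC)cc(OCc2ccccc2)cc1OCc1ccccc1)C(C(OS(C)(=O)=O)c1ccc(OCOC)cc1)c1c(OCOC)cc(OCc3ccccc3)c2c1O[C@H](c1ccc(OCOC)cc1)CC2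
F4 | step 6 | {(S)-5-(benzyloxy)-7-(methoxymethoxy)-2-[4-(methoxymethoxy)phenyl]chroman-8-yl}boronic acid | OB(O)c1c(OCOC)cc(OCc3ccccc3)c2c1O[C@H](c1ccc(OCOC)cc1)CC2
F5 | step 6 | (E)-1-[2,4-bis(benzyloxy)-6-(methoxymethoxy)phenyl]-3-[4-(methoxymethoxy)phenyl]prop-2-en-1-one | O=C(c1c(OCOC)cc(OCc2ccccc2)cc1OCc1ccccc1)/C=C/c1ccc(OCOC)cc1
F6 | step 6 | 2,3-dibromo-1-[2,4-bis(benzyloxy)-6-(methoxymethoxy)phenyl]-3-[4-(methoxymethoxy)phenyl]propan-1-one (racemic anti-addition product; not isolated) | O=C(C(Br)C(Br)c1ccc(OCOC)cc1)c1c(OCOC)cc(OCc2ccccc2)cc1OCc1ccccc1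
F7 | step 6 | (Z)-2-bromo-1-[2,4-bis(benzyloxy)-6-(methoxymethoxy)phenyl]-3-[4-(methoxymethoxy)phenyl]prop-2-en-1-one | O=C(c1c(OCOC)cc(OCc2ccccc2)cc1OCc1ccccc1)/C(Br)=C/c1ccc(OCOC)cc1
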